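**Retrosynthetic overview**

1. Locants follow the target skeleton, (1S)-1,4,10-trihydroxy-8-methyl-3,7-dioxo-1,3-dihydro-7H-isobenzofuro[4,5-b][1,4]benzodioxepine-5,11-dicarbaldehyde: ring A = C-7a to C-11a, ring B = C-3a, C-4, C-5, C-5a, C-12a, C-12b; O-6 is the ester oxygen, O-12 the ether oxygen.
2. Last disconnection: hydrogenolysis of a 10-O-benzyl ether and of a 1-phenylethyl acetal at C-1; the C-1 stereocentre is set early, on ring B, by crystallisation-driven equilibration of the two acetal epimers.
3. Key disconnection: O-12–C-11a (ring-closing SNAr) together with C-7–O-6, made in one flask from a ring-B phthalide triol and a ring-A imidoyl chloride; C-7 travels as an N-butyl imidate and is hydrolysed to the lactone in the same operation.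
4. Enabling feature: C-11a lies between C-11 (formyl) and C-7a (which carries C-7), so a C-11a–F bond is doubly ortho-activated. On ring B the O-6 hydroxyl (ortho to the 5-formyl group, para to the C-3 lactone carbonyl) is far more acidic than the O-12 hydroxyl, so the carboxyl-level carbon goes to O-6 and O-12 closes the ring; an imidate, unlike an ester, cannot migrate between the two.
5. Ring order: both benzene rings come from the starting materials (1,2,4-trimethoxybenzene; 3-fluoro-5-methylphenol); the lactol/lactone ring is closed in step 5, the dioxepinone ring in step 14.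

Key step: step 14

Remark (assumption): a 3-hydroxyphthalide lactol epimerises through its open formyl-acid form in base or protic acid, so the (1S)-lactol is liberated only in the last step under neutral aprotic conditions and is assumed to hold its configuration when isolated and stored cold as a solid.

Remark (assumption): of the two acetal epimers formed in step 7, one is assumed to crystallise from the equilibrating mixture, and the alcohol enantiomer that makes this the (3S)-epimer is chosen by trial; the fallback for step 7 applies if neither epimer crystallises preferentially.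

**Route**

Step 1
Reactants: 1 1,2,4-trimethoxybenzene
Product: 2 2,3,6-trimethoxybenzaldehyde
Conditions: n-BuLi, THF, 0 °C to rt; DMF, 0 °C; aq. HCl
Reagents that add atoms: N,N-dimethylformamide CN(C)C=O
Why: Directed ortho-metalation should occur at the C–H flanked by two methoxy groups (most acidic, doubly coordinated), and formylation with DMF places the future 5-formyl carbon between the future O-6 and 4-O.

Step 2
Reactants: 2 2,3,6-trimethoxybenzaldehyde
Product: 3 3-bromo-2,5,6-trimethoxybenzaldehyde
Conditions: NBS, MeCN, 0 °C to rt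
Reagents that add atoms: N-bromosuccinimide O=C1CCC(=O)N1Br
Why: Electrophilic aromatic bromination should go to the one free position that is para to a methoxy group, ortho to another and meta to the formyl group.

Step 3
Reactants: 3 3-bromo-2,5,6-trimethoxybenzaldehyde
Product: 4 1-bromo-3-(dimethoxymethyl)-2,4,5-trimethoxybenzene
Conditions: HC(OMe)3 (neat), TsOH·H2O (cat.), rt
Reagents that add atoms: trimethyl orthoformate COC(OC)OC
Why: Acid-catalysed acetalisation masks the aldehyde against the two organolithium steps that follow.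

Step 4
Reactants: 4 1-bromo-3-(dimethoxymethyl)-2,4,5-trimethoxybenzene
Product: 5 3-(dimethoxymethyl)-2,4,5-trimethoxybenzoic acid
Conditions: n-BuLi, THF, −78 °C; CO2 (gas), −78 °C to 0 °C; AcOH (1 equiv), cold water
Reagents that add atoms: carbon dioxide O=C=O
Why: Bromine–lithium exchange and carboxylation of the aryllithium install the carbon that becomes the C-3 lactone carbonyl, and the buffered work-up keeps the acetal.

Step 5
Reactants: 5 3-(dimethoxymethyl)-2,4,5-trimethoxybenzoic acid
Product: 6 6-formyl-3-hydroxy-4,5,7-trimethoxyisobenzofuran-1(3H)-one (racemic lactol)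
Conditions: s-BuLi (2.2 equiv), TMEDA, THF, −78 °C; DMF, −78 °C to 0 °C; 2 M aq. HCl, THF, rt
Reagents that add atoms: N,N-dimethylformamide CN(C)C=O; water O
Why: Carboxylate-directed ortho-lithiation (the only aromatic C–H, also ortho to a methoxy group) and formylation give a 2-formylbenzoic acid that should close to the 3-hydroxyphthalide on acidification while the same acid unmasks the 6-formyl group; the lactol carbon forms as a racemate.

Step 6
Reactants: 6 6-formyl-3-hydroxy-4,5,7-trimethoxyisobenzofuran-1(3H)-one
Product: 7 6-formyl-3,4,5,7-tetrahydroxyisobenzofuran-1(3H)-one (racemic lactol)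
Conditions: BBr3, CH2Cl2, −78 °C to rt; ice water
Reagents that add atoms: none
Why: Lewis acid-mediated cleavage of the three aryl methyl ethers with BBr3 should free all phenols, and aqueous work-up returns the lactol.

Step 7
Reactants: 7 6-formyl-3,4,5,7-tetrahydroxyisobenzofuran-1(3H)-one
Product: 9 (3S)-6-formyl-4,5,7-trihydroxy-3-(1-phenylethoxy)isobenzofuran-1(3H)-one, via (3R)-acetal epimer 8 (not isolated)
Conditions: 1-phenylethanol (2 equiv, used as whichever enantiomer delivers the (3S)-acetal on crystallisation), PPTS (cat.), 4 Å molecular sieves, toluene–THF, 45 °C; then concentrate, slurry in toluene–heptane, PPTS (cat.), 40 °C to rt; filter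
Reagents that add atoms: 1-phenylethanol CC(O)c1ccccc1
Why: Acid-catalysed acetalisation (pseudo-ester formation) of the lactol with the enantiopure alcohol gives both C-3 epimers, which interconvert under the same acid catalysis through reversible loss of the alkoxy group (phthalidyl oxocarbenium ion), so that selective crystallisation of the (3S)-epimer 9 should drain the dissolved (3R)-epimer 8 into it (crystallisation-induced diastereomer transformation, as known for alkoxyfuranone and alkoxyphthalide acetals of chiral alcohols), which fixes the stereocentre of the target.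

Step 8
Reactants: 10 3-fluoro-5-methylphenol
Product: 11 4-bromo-3-fluoro-5-methylphenol
Conditions: NBS, MeCN, −10 °C
Reagents that add atoms: N-bromosuccinimide O=C1CCC(=O)N1Br
Why: Electrophilic bromination of the phenol should be para-selective, as it is for 3,5-dimethylphenol.

Step 9
Reactants: 11 4-bromo-3-fluoro-5-methylphenol
Product: 12 5-(benzyloxy)-2-bromo-1-fluoro-3-methylbenzene
Conditions: BnBr, K2CO3, DMF, rt
Reagents that add atoms: benzyl bromide BrCc1ccccc1
Why: Williamson ether synthesis protects the phenol as a benzyl ether that the last step removes.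

Step 10
Reactants: 12 5-(benzyloxy)-2-bromo-1-fluoro-3-methylbenzene
Product: 13 6-(benzyloxy)-3-bromo-2-fluoro-4-methylbenzaldehyde
Conditions: LiN(iPr)2, THF, −78 °C; DMF, −78 °C to 0 °C; aq. HCl
Reagents that add atoms: N,N-dimethylformamide CN(C)C=O
Why: Directed ortho-metalation: the C–H between fluorine and the benzyloxy group is by far the most acidic, the amide base does not exchange the bromide, and at −78 °C the 2-fluoroaryllithium should not lose LiF before DMF traps it.

Step 11
Reactants: 13 6-(benzyloxy)-3-bromo-2-fluoro-4-methylbenzaldehyde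
Product: 14 1-(benzyloxy)-4-bromo-2-(dimethoxymethyl)-3-fluoro-5-methylbenzene
Conditions: HC(OMe)3 (neat), TsOH·H2O (cat.), rt
Reagents that add atoms: trimethyl orthoformate COC(OC)OC
Why: Acetalisation protects the aldehyde from the Grignard reagent of the next step.

Step 12
Reactants: 14 1-(benzyloxy)-4-bromo-2-(dimethoxymethyl)-3-fluoro-5-methylbenzene
Product: 15 4-(benzyloxy)-N-butyl-2-fluoro-3-formyl-6-methylbenzamide
Conditions: iPrMgCl·LiCl, THF, −20 °C; n-BuNCO, −20 °C to 0 °C; 1 M aq. HCl, THF, rt
Reagents that add atoms: butyl isocyanate CCCCN=C=O; water O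
Why: Bromine–magnesium exchange (turbo-Grignard, helped by the ortho fluorine and giving an arylmagnesium that keeps its fluoride at this temperature) and addition to the isocyanate should give the secondary amide, and the acidic work-up removes the acetal.

Step 13
Reactants: 15 4-(benzyloxy)-N-butyl-2-fluoro-3-formyl-6-methylbenzamide
Product: 16 (Z)-4-(benzyloxy)-N-butyl-2-fluoro-3-formyl-6-methylbenzenecarboximidoyl chloride
Conditions: (COCl)2, 2,6-lutidine, CH2Cl2, 0 °C to rt; evaporate, take up in toluene, filter; use at once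
Reagents that add atoms: oxalyl chloride O=C(Cl)C(=O)Cl
Why: Secondary amides are converted into imidoyl chlorides by oxalyl chloride and a hindered pyridine base, conditions that should leave an aryl aldehyde untouched.

Step 14
Reactants: 9 (3S)-6-formyl-4,5,7-trihydroxy-3-(1-phenylethoxy)isobenzofuran-1(3H)-one; 16 (Z)-4-(benzyloxy)-N-butyl-2-fluoro-3-formyl-6-methylbenzenecarboximidoyl chloride
Product: 19 (1S)-10-(benzyloxy)-4-hydroxy-8-methyl-3,7-dioxo-1-(1-phenylethoxy)-1,3-dihydro-7H-isobenzofuro[4,5-b][1,4]benzodioxepine-5,11-dicarbaldehyde, via open O-aryl imidate 17 (not isolated), via cyclic imidate 18 (not isolated)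
Conditions: NaH (1.0 equiv), DMF, 0 °C, argon; 16, 0 °C to rt; dilute with DMF to 0.01 M, Cs2CO3 (3 equiv), 45 °C; 1 M aq. HCl–THF, 0 °C to rt
Reagents that add atoms: water O
Why: One equivalent of NaH ionises the most acidic hydroxyl of 9 (5-OH, the future O-6: ortho to the formyl group, para to the lactone carbonyl and hydrogen-bonded by 4-OH), which should displace chloride from 16 to give imidate 17 (O-imidoylation of a phenoxide, as used to make Chapman rearrangement substrates); Cs2CO3 then frees the neighbouring 4-O phenoxide (the future O-12), which attacks the fluorine-bearing ring-A carbon lying between the formyl-bearing and the imidoyl-bearing carbons and expels fluoride through a Meisenheimer adduct (intramolecular SNAr, the reaction type that closes dibenzoxazepinones and depsidones from 2-fluoroaryl carbonyl compounds), and cold dilute acid finally hydrolyses the cyclic O-aryl imidate 18 to the lactone 19 with loss of butylamine (as 2-iminocoumarins give coumarins). The dioxepine ring is thus closed by addition–elimination of the tethered phenoxide at an sp2 carbon (seven-membered closure), with both ring-fusion bonds and the imidate already in place. No stereocentre is created, and the C-3 acetal of 9 should survive because it is inert to base and meets dilute acid only briefly at 0 °C. The step needs the carboxyl-level carbon on the future O-6 and the aryl ether on the future O-12, and it needs that carbon not to move between the two catechol oxygens once the second phenoxide exists. The first is secured by the acidity order of ring B (5-OH well above 4-OH and above the doubly chelated, carbonyl-flanked 7-OH), the second by the imidate itself, whose O-to-O transfer would require an alkylamide anion in the tetrahedral intermediate, whereas a catechol monoester would equilibrate and, under Curtin–Hammett control, close mainly to the isomeric depsidone. High dilution and exclusion of air are meant to suppress intermolecular substitution and oxidation of the electron-rich phenoxide.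

Step 15
Reactants: 19 (1S)-10-(benzyloxy)-4-hydroxy-8-methyl-3,7-dioxo-1-(1-phenylethoxy)-1,3-dihydro-7H-isobenzofuro[4,5-b][1,4]benzodioxepine-5,11-dicarbaldehyde
Product: 20 (1S)-1,4,10-trihydroxy-8-methyl-3,7-dioxo-1,3-dihydro-7H-isobenzofuro[4,5-b][1,4]benzodioxepine-5,11-dicarbaldehyde
Conditions: H2 (1 atm), 10% Pd/C, EtOAc, rt; filter under argon, evaporate below 20 °C
Reagents that add atoms: none
Why: Hydrogenolysis over Pd/C should cleave the aryl benzyl ether and the benzylic O–CH(CH3)Ph bond of the acetal; since no bond to C-1 is broken the lactol is released with retention as the (1S)-hemiacetal under neutral aprotic conditions, and the two chelated ortho-hydroxy aldehydes are expected to be reduced more slowly than the benzylic C–O bonds.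

**Compound list**

1 | 1,2,4-trimethoxybenzene | COc1ccc(OC)c(OC)c1 | starting material
2 | 2,3,6-trimethoxybenzaldehyde | O=Cc1c(OC)ccc(OC)c1OC | intermediate
3 | 3-bromo-2,5,6-trimethoxybenzaldehyde | O=Cc1c(OC)c(Br)cc(OC)c1OC | intermediate
4 | 1-bromo-3-(dimethoxymethyl)-2,4,5-trimethoxybenzene | COC(OC)c1c(OC)c(Br)cc(OC)c1OC | intermediate
5 | 3-(dimethoxymethyl)-2,4,5-trimethoxybenzoic acid | COC(OC)c1c(OC)c(C(=O)O)cc(OC)c1OC | intermediate
6 | 6-formyl-3-hydroxy-4,5,7-trimethoxyisobenzofuran-1(3H)-one (racemic lactol) | COc1c(OC)c(C=O)c(OC)c2c1C(O)OC2=O | intermediate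
7 | 6-formyl-3,4,5,7-tetrahydroxyisobenzofuran-1(3H)-one (racemic lactol) | Oc1c(O)c(C=O)c(O)c2c1C(O)OC2=O | intermediate
8 | (3R)-6-formyl-4,5,7-trihydroxy-3-(1-phenylethoxy)isobenzofuran-1(3H)-one (here and throughout, the SMILES omit the configuration of the enantiopure 1-phenylethyl group) | Oc1c(O)c(C=O)c(O)c2c1[C@H](OC(C)c3ccccc3)OC2=O | intermediate
9 | (3S)-6-formyl-4,5,7-trihydroxy-3-(1-phenylethoxy)isobenzofuran-1(3H)-one | Oc1c(O)c(C=O)c(O)c2c1[C@@H](OC(C)c3ccccc3)OC2=O | intermediate
10 | 3-fluoro-5-methylphenol | Cc1cc(O)cc(F)c1 | starting material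
11 | 4-bromo-3-fluoro-5-methylphenol | Cc1cc(O)cc(F)c1Br | intermediate
12 | 5-(benzyloxy)-2-bromo-1-fluoro-3-methylbenzene | Cc1cc(OCc2ccccc2)cc(F)c1Br | intermediate
13 | 6-(benzyloxy)-3-bromo-2-fluoro-4-methylbenzaldehyde | Cc1cc(OCc2ccccc2)c(C=O)c(F)c1Br | intermediate
14 | 1-(benzyloxy)-4-bromo-2-(dimethoxymethyl)-3-fluoro-5-methylbenzene | COC(OC)c1c(F)c(Br)c(C)cc1OCc2ccccc2 | intermediate
15 | 4-(benzyloxy)-N-butyl-2-fluoro-3-formyl-6-methylbenzamide | CCCCNC(=O)c1c(C)cc(OCc2ccccc2)c(C=O)c1F | intermediate
16 | (Z)-4-(benzyloxy)-N-butyl-2-fluoro-3-formyl-6-methylbenzenecarboximidoyl chloride | CCCC/N=C(\Cl)c1c(C)cc(OCc2ccccc2)c(C=O)c1F | intermediate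
17 | (3S)-6-formyl-4,7-dihydroxy-1-oxo-3-(1-phenylethoxy)-1,3-dihydroisobenzofuran-5-yl 4-(benzyloxy)-N-butyl-2-fluoro-3-formyl-6-methylbenzenecarboximidate (C=N geometry not fixed) | Oc1c(OC(=NCCCC)c4c(C)cc(OCc5ccccc5)c(C=O)c4F)c(C=O)c(O)c2c1[C@@H](OC(C)c3ccccc3)OC2=O | intermediate
18 | (1S)-10-(benzyloxy)-7-(butylimino)-4-hydroxy-8-methyl-3-oxo-1-(1-phenylethoxy)-1,3-dihydro-7H-isobenzofuro[4,5-b][1,4]benzodioxepine-5,11-dicarbaldehyde (C=N geometry not fixed) | Cc1cc(OCc4ccccc4)c(C=O)c2c1C(=NCCCC)Oc1c(C=O)c(O)c3c(c1O2)[C@@H](OC(C)c5ccccc5)OC3=O | intermediate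
19 | (1S)-10-(benzyloxy)-4-hydroxy-8-methyl-3,7-dioxo-1-(1-phenylethoxy)-1,3-dihydro-7H-isobenzofuro[4,5-b][1,4]benzodioxepine-5,11-dicarbaldehyde | Cc1cc(OCc4ccccc4)c(C=O)c2c1C(=O)Oc1c(C=O)c(O)c3c(c1O2)[C@@H](OC(C)c5ccccc5)OC3=O | intermediate
20 | (1S)-1,4,10-trihydroxy-8-methyl-3,7-dioxo-1,3-dihydro-7H-isobenzofuro[4,5-b][1,4]benzodioxepine-5,11-dicarbaldehyde | Cc1cc(O)c(C=O)c2c1C(=O)Oc1c(C=O)c(O)c3c(c1O2)[C@@H](O)OC3=O | target

**Totals**

Total step count: 15. Longest linear sequence: 9 steps (steps 1 to 7, then 14 and 15).

**Steps most likely to fail, with fallbacks**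

Step 14. What may go wrong: imidoylation at the wrong hydroxyl, intermolecular substitution competing with ring closure, or opening of the cyclic imidate to the amide instead of loss of butylamine during hydrolysis. Fallback (ether first, lactone second), setting out from 14 and 9 and returning at 19. Bromine–magnesium exchange on 14 (iPrMgCl·LiCl, THF, −20 °C), carboxylation with CO2 and aqueous acid should give 4-(benzyloxy)-2-fluoro-3-formyl-6-methylbenzoic acid F1. Intermolecular SNAr of the polyphenoxide of 9 on F1 (Cs2CO3, DMSO, 60 °C), in which the most electron-rich oxygen (4-O, not conjugated to any carbonyl) should react, would give the diaryl ether acid 4-(benzyloxy)-3-formyl-2-{[(3S)-6-formyl-5,7-dihydroxy-1-oxo-3-(1-phenylethoxy)-1,3-dihydroisobenzofuran-4-yl]oxy}-6-methylbenzoic acid F2. Lactonisation of F2 onto the neighbouring 5-hydroxyl with trifluoroacetic anhydride (toluene, 0 °C to rt), the classical depsidone closure, leads back to 19.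

Step 15. What may go wrong: over-reduction of the formyl groups or of the benzylic lactone C–O bond while the secondary benzylic acetal ether is cleaved slowly, or partial epimerisation of the freed lactol. Fallback, setting out from 19 and returning at 20. BCl3 (CH2Cl2, −78 °C to 0 °C, then water) should remove the benzyl ether and the acetal to give racemic 1,4,10-trihydroxy-8-methyl-3,7-dioxo-1,3-dihydro-7H-isobenzofuro[4,5-b][1,4]benzodioxepine-5,11-dicarbaldehyde F3, whose C-1 enantiomers interconvert through the open form. Lipase-catalysed dynamic kinetic acetylation of the lactol hydroxyl (vinyl acetate, a lipase of the required enantiopreference chosen by screening, toluene, rt; the reaction type known for 5-hydroxyfuranones) would give (1S)-5,11-diformyl-4,10-dihydroxy-8-methyl-3,7-dioxo-1,3-dihydro-7H-isobenzofuro[4,5-b][1,4]benzodioxepin-1-yl acetate F4. Lipase-mediated butanolysis of F4 (n-BuOH, tert-butyl methyl ether, rt), which cleaves the acyl–oxygen bond and so keeps C-1, gives 20.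

Step 7. What may go wrong: preferential crystallisation of neither epimer, so that the equilibrium is not drained towards the required acetal, or acid-promoted ionisation of the secondary benzylic alcohol with loss of its enantiopurity. Fallback (robust achiral acetal, configuration by chromatographic resolution), setting out from 7 and returning at 20. Benzyl alcohol and PPTS (toluene–THF, 4 Å molecular sieves, 60 °C) should give racemic 3-(benzyloxy)-6-formyl-4,5,7-trihydroxyisobenzofuran-1(3H)-one F5, from which preparative chromatography on a chiral stationary phase separates (3S)-3-(benzyloxy)-6-formyl-4,5,7-trihydroxyisobenzofuran-1(3H)-one F6. F6 is carried through the conditions of step 14 with 16, via the open imidate (3S)-3-(benzyloxy)-6-formyl-4,7-dihydroxy-1-oxo-1,3-dihydroisobenzofuran-5-yl 4-(benzyloxy)-N-butyl-2-fluoro-3-formyl-6-methylbenzenecarboximidate F7 and the cyclic imidate (1S)-1,10-bis(benzyloxy)-7-(butylimino)-4-hydroxy-8-methyl-3-oxo-1,3-dihydro-7H-isobenzofuro[4,5-b][1,4]benzodioxepine-5,11-dicarbaldehyde F8, to (1S)-1,10-bis(benzyloxy)-4-hydroxy-8-methyl-3,7-dioxo-1,3-dihydro-7H-isobenzofuro[4,5-b][1,4]benzodioxepine-5,11-dicarbaldehyde F9. Hydrogenolysis of F9 under the conditions of step 15 gives 20.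

**Further compounds**

F1 | step 14 | 4-(benzyloxy)-2-fluoro-3-formyl-6-methylbenzoic acid | Cc1cc(OCc2ccccc2)c(C=O)c(F)c1C(=O)O
F2 | step 14 | 4-(benzyloxy)-3-formyl-2-{[(3S)-6-formyl-5,7-dihydroxy-1-oxo-3-(1-phenylethoxy)-1,3-dihydroisobenzofuran-4-yl]oxy}-6-methylbenzoic acid | Cc1cc(OCc4ccccc4)c(C=O)c(Oc2c(O)c(C=O)c(O)c3c2[C@@H](OC(C)c5ccccc5)OC3=O)c1C(=O)O
F3 | step 15 | 1,4,10-trihydroxy-8-methyl-3,7-dioxo-1,3-dihydro-7H-isobenzofuro[4,5-b][1,4]benzodioxepine-5,11-dicarbaldehyde (racemate, C-1 enantiomers interconverting) | Cc1cc(O)c(C=O)c2c1C(=O)Oc1c(C=O)c(O)c3c(c1O2)C(O)OC3=O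
F4 | step 15 | (1S)-5,11-diformyl-4,10-dihydroxy-8-methyl-3,7-dioxo-1,3-dihydro-7H-isobenzofuro[4,5-b][1,4]benzodioxepin-1-yl acetate | Cc1cc(O)c(C=O)c2c1C(=O)Oc1c(C=O)c(O)c3c(c1O2)[C@@H](OC(C)=O)OC3=O
F5 | step 7 | 3-(benzyloxy)-6-formyl-4,5,7-trihydroxyisobenzofuran-1(3H)-one (racemate) | Oc1c(O)c(C=O)c(O)c2c1C(OCc3ccccc3)OC2=O
F6 | step 7 | (3S)-3-(benzyloxy)-6-formyl-4,5,7-trihydroxyisobenzofuran-1(3H)-one | Oc1c(O)c(C=O)c(O)c2c1[C@@H](OCc3ccccc3)OC2=O
F7 | step 7 | (3S)-3-(benzyloxy)-6-formyl-4,7-dihydroxy-1-oxo-1,3-dihydroisobenzofuran-5-yl 4-(benzyloxy)-N-butyl-2-fluoro-3-formyl-6-methylbenzenecarboximidate | Oc1c(OC(=NCCCC)c4c(C)cc(OCc5ccccc5)c(C=O)c4F)c(C=O)c(O)c2c1[C@@H](OCc3ccccc3)OC2=O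
F8 | step 7 | (1S)-1,10-bis(benzyloxy)-7-(butylimino)-4-hydroxy-8-methyl-3-oxo-1,3-dihydro-7H-isobenzofuro[4,5-b][1,4]benzodioxepine-5,11-dicarbaldehyde | Cc1cc(OCc4ccccc4)c(C=O)c2c1C(=NCCCC)Oc1c(C=O)c(O)c3c(c1O2)[C@@H](OCc5ccccc5)OC3=O
F9 | step 7 | (1S)-1,10-bis(benzyloxy)-4-hydroxy-8-methyl-3,7-dioxo-1,3-dihydro-7H-isobenzofuro[4,5-b][1,4]benzodioxepine-5,11-dicarbaldehyde | Cc1cc(OCc4ccccc4)c(C=O)c2c1C(=O)Oc1c(C=O)c(O)c3c(c1O2)[C@@H](OCc5ccccc5)OC3=O
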